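**Remarks on the chemistry (assumptions)**

- Benzofuran numbering is used throughout: O1, C2, C3, C3a, C4–C7, C7a. Ring A is the six-membered ring, ring B the five-membered cyclic ether.
- The open-chain cyclisation precursor 12 has the CIP descriptor R (aryl > CH2Ar > CH3), not S. The same carbon becomes 3S in 14 only because C2 outranks C3a once it bears oxygen; nothing is inverted.
- The ring A silyl ether is carried as triisopropylsilyl instead of tert-butyldimethylsilyl. It sits para to an acetyl group in 2 and 3 and must survive two carbonate-mediated alkylations. The skeletons and the ring closure are unchanged.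

## Structural features

Compound 19 is a 2,3-dihydrobenzofuran-6(5H)-one. Ring A is a cyclohexa-2,4-dienone (C6=O, C7=C7a, C3a=C4) fused through C3a–C7a to ring B (O1, C2, C3). C2 carries a 3,4,5-trimethoxyphenyl group and C3 a methyl group; these adjacent stereocentres are trans (2S,3S). The third stereocentre, C5 (S), is quaternary (methoxy, allyl) and lies next to the C6 carbonyl. It is separated from C3 by the sp2 atoms C3a and C4, so ring B gives no useful bias, and the allyl group has to end up on the face of the C3 methyl. The fragile part is the 6-allyl-6-methoxycyclohexa-2,4-dienone unit: the allyl group can shift by [3,3] processes to C3a or to the C6 oxygen, acid starts dienone–phenol chemistry, and the benzylic C2–O1 bond is sensitive to acid and hydrogenolysis. The real difficulty is to create C5 in the right configuration late, in a ring that cannot rearomatise, without heat, strong base or acid. The key step uses the fact that C2 is both benzylic to the trioxygenated ring and bonded to O1. With the para oxygen of that ring free, C2 is the exocyclic carbon of a para-quinone methide, and the ring A phenol oxygen on C7a can add to it in a five-membered closure. Ring A is kept without its C5 oxygen until after that step, so that it is the harder ring to oxidise.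

## Logic of the disconnections

19 ⇒ 18. The O–CH3 bond on the C5 oxygen is cut. This exposes C5 as a carbinol carbon and therefore as a former carbonyl carbon. Nothing is gained in skeleton, but the next cut becomes possible. The forward step must methylate a tertiary alcohol without making a free alkoxide, and without acid or heat.

18 ⇒ 17. The C5–CH2 bond of the allyl group is cut. C5 then becomes one carbonyl of an ortho-quinone whose C6 carbonyl is deactivated as the vinylogous ester of O1. The quaternary stereocentre and the side chain disappear, and ring A becomes planar. The forward step must add allyl 1,2 at C5 on the Re face under reagent control.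

17 ⇒ 16. The C5–O bond is cut and ring A is rearomatised to the C6 phenol. This gives a stable dihydrobenzofuran and postpones the C5 oxygen until after the oxidative ring closure. The forward step must oxygenate C5 and not C7; the para position C3a is blocked.

16 ⇒ 15 ⇒ 14. The O–Si bond at C6 and the O–CH3 bond on the para oxygen of the C2 aryl group are cut. The free para-hydroxyl is what the key step needs, and the silyl group is what keeps the two phenols apart during methylation. The forward steps must not open ring B through the phenoxide.

14 ⇒ 12 (through 13). The O1–C2 bond is cut. Ring B and the C2 stereocentre are removed, and what remains is a 1,2-diarylpropane with one stereocentre. The forward step must oxidise only the dimethoxyphenol ring and close trans to the C3 methyl.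

12 ⇒ 11 ⇒ 10. The two O–benzyl bonds are cut, then the C3–H and C2–H bonds. The single stereocentre is traced to the hydrogenation of an (E)-1,2-diarylpropene, the best-precedented substrate class for iridium phosphinooxazoline catalysts. The forward step needs geometrically pure 10.

10 ⇒ 9 ⇒ 3 + 8 (8 from 7). The C2=C3 double bond is traced to a tertiary alcohol, and the C2–C3 σ bond is then cut. This gives two aromatic fragments of similar size. The forward steps must form a benzylic Grignard reagent without Wurtz coupling and dehydrate under thermodynamic control to the E alkene.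

7 ⇒ 6 ⇒ 5 ⇒ 4 and 3 ⇒ 2 ⇒ 1. These are functional-group changes and protections down to the two commercial compounds. The only demand is to tell the two hydroxyls of 1 apart; the hydrogen bond of the 2'-OH to the acetyl group does this.

## Other disconnections considered

Alternative 1: The cut is the C7–C7a bond of ring A, with ring B present as a γ-butyrolactone in keto lactone A2.
- Forward key step: a lithium silylamide base forms the methyl ketone enolate (C7), which acylates on the lactone carbonyl (C7a). Acid work-up dehydrates the hemiketal to the vinylogous ester A1, and loss of the silanol across C3a–C4 would then give 19.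
- In favour: no phenol or quinone oxidation is needed, and the sensitive dienone appears only at the very end. C5 is made in an open chain, where established methods for tertiary α-alkoxy ketones apply. On control of C5 this alternative is the better of the two.
- Against: A2 carries the quaternary centre, the silyloxy carbinol and the lactone stereocentres in one acyclic array, and needs a demanding aldol to assemble. The base must choose the methyl ketone over the lactone α-hydrogen at C3a. The tetrahedral intermediate can open ring B by expelling the C2 alkoxide, and the β-silyloxy ketone can undergo retro-aldol cleavage.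
- Comparison: the Claisen-type condensation is as well known as quinone methide trapping (equal). The trans C2/C3 relation is thermodynamic in both plans (equal). The step count to A2 is estimated to be clearly above the 15 steps of the chosen route, with less convergence.

Alternative 2: The cuts are C3–C3a and O1–C2, the latter at the lactol oxidation level.
- Forward key step: the enamine of A5 with a silyl-protected diarylprolinol catalyst adds to A4 at the unsubstituted carbon para to the methoxy-bearing one. Aromatisation and hemiacetal closure give lactol A3.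
- In favour: C3 and ring B are set in one catalytic step from two cheap achiral compounds. In step economy up to ring B this is better than the nine steps to 12, and the regiochemistry on the quinone is secured by the methoxy group.
- Against: A3 has no C2 aryl group, and its ring A carries C5–OH and C6–OMe. The aryl group would have to be added to the lactol with an aryl Grignard reagent, without control at C2, and ring B reclosed by ionisation. C3 is labile while it is α to an aldehyde. The ring would then have to be oxidised with loss of the C6 methyl group to reach 17; attack at C7a, para to the C5 hydroxyl, would open ring B instead.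
- Comparison: the trans closure rests on the same thermodynamic preference (equal). The problem at C5 is untouched, because the route joins the chosen one at 17 (equal). The chosen plan is longer but gets to 17 without an ambiguous para/ortho oxidation of a ring that already holds O1.

Alternative 3: The cut is O1–C7a.
- Forward key step: anodic oxidation of catechol A7 in a perchlorate electrolyte with a fluorinated alcohol co-solvent gives its ortho-quinone. The C2 hydroxyl adds to C7a in a 5-exo-trig conjugate addition, the same mode as the ring closure of catecholamine-derived ortho-quinones. The adduct is oxidised again to A6, which is identical with 17.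
- In favour: it delivers 17 directly, so the silyl ether, its removal and the C5/C7 question of the phenol oxygenation all fall away; this is better in step economy and in regiochemistry of oxygenation. No chemical oxidant is used. C2 is preset, so no thermodynamic closure is relied on.
- Against: A7 needs two contiguous stereocentres before closure, against one in 12. An alcohol is a weak nucleophile for an ortho-quinone, so intermolecular quinone–catechol coupling and attack at C7 compete. The benzylic alcohol next to the trimethoxyphenyl ring can ionise in the acidic fluorinated medium.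
- Comparison: the endgame from 17 is the same (equal). Ring formation is polar conjugate addition in both plans (equal in kind), but here the electrophile is ring A and the stereochemical burden is moved to the precursor.

Key step: step 10

## Route

Step 1
Reactants: 1 2',4'-dihydroxyacetophenone
Product: 2 1-[2-hydroxy-4-(triisopropylsilyloxy)phenyl]ethan-1-one
Conditions: TIPSCl (1.05 equiv), imidazole (2 equiv), CH2Cl2, 0 °C to rt
Reagents that add atoms: triisopropylsilyl chloride, CC(C)[Si](Cl)(C(C)C)C(C)C
Why: Selective phenol silylation: the 2'-OH is tied up in a hydrogen bond to the acetyl oxygen and is hindered, so the bulky chlorosilane reacts only at the free 4'-OH.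

Step 2
Reactants: 2 1-[2-hydroxy-4-(triisopropylsilyloxy)phenyl]ethan-1-one
Product: 3 1-[2-(benzyloxy)-4-(triisopropylsilyloxy)phenyl]ethan-1-one
Conditions: BnBr (1.3 equiv), K2CO3 (2 equiv), Bu4NI (5 mol %), dry acetone, 55 °C
Reagents that add atoms: benzyl bromide, BrCc1ccccc1
Why: Williamson ether synthesis on the chelated phenol with iodide catalysis; the hindered triisopropylsilyl ether is expected to survive anhydrous carbonate in acetone.

Step 3
Reactants: 4 syringaldehyde (4-hydroxy-3,5-dimethoxybenzaldehyde)
Product: 5 4-(benzyloxy)-3,5-dimethoxybenzaldehyde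
Conditions: BnBr (1.2 equiv), K2CO3 (1.5 equiv), DMF, 60 °C
Reagents that add atoms: benzyl bromide, BrCc1ccccc1
Why: Williamson ether synthesis of an acidic 2,6-dimethoxyphenol; the aldehyde has no α-hydrogen and is inert.

Step 4
Reactants: 5 4-(benzyloxy)-3,5-dimethoxybenzaldehyde
Product: 6 [4-(benzyloxy)-3,5-dimethoxyphenyl]methanol
Conditions: NaBH4 (1 equiv), MeOH–THF, 0 °C
Reagents that add atoms: none
Why: Borohydride reduction of an aromatic aldehyde; the ethers are untouched.

Step 5
Reactants: 6 [4-(benzyloxy)-3,5-dimethoxyphenyl]methanol
Product: 7 2-(benzyloxy)-5-(chloromethyl)-1,3-dimethoxybenzene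
Conditions: SOCl2 (1.2 equiv), CH2Cl2, 0 °C; used crude
Reagents that add atoms: thionyl chloride, O=S(Cl)Cl
Why: Chlorodehydroxylation of an electron-rich benzylic alcohol through its chlorosulfite; the chloride is kept cold and used at once because it ionises easily.

Step 6
Reactants: 7 2-(benzyloxy)-5-(chloromethyl)-1,3-dimethoxybenzene; 3 1-[2-(benzyloxy)-4-(triisopropylsilyloxy)phenyl]ethan-1-one
Product: 9 1-[4-(benzyloxy)-3,5-dimethoxyphenyl]-2-[2-(benzyloxy)-4-(triisopropylsilyloxy)phenyl]propan-2-ol (racemic), via benzylic Grignard reagent 8 (not isolated)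
Conditions: 7 (1.5 equiv) added slowly to Mg turnings (4 equiv, activated with BrCH2CH2Br), THF, 0 °C; then 3, −10 °C to rt; sat. aq. NH4Cl
Reagents that add atoms: none
Why: Grignard addition to a ketone; slow addition to excess activated Mg at 0 °C keeps Wurtz coupling of the benzylic halide low, and benzylic Grignard reagents add to acetophenones faster than they enolise them. The carbinol centre is racemic and is destroyed in step 7.

Step 7
Reactants: 9 1-[4-(benzyloxy)-3,5-dimethoxyphenyl]-2-[2-(benzyloxy)-4-(triisopropylsilyloxy)phenyl]propan-2-ol
Product: 10 (E)-1-[4-(benzyloxy)-3,5-dimethoxyphenyl]-2-[2-(benzyloxy)-4-(triisopropylsilyloxy)phenyl]prop-1-ene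
Conditions: p-TsOH·H2O (5 mol %), 4 Å MS, toluene (0.05 M), 80 °C; E isomer purified by crystallisation or chromatography
Reagents that add atoms: none
Why: Acid-catalysed E1 dehydration through the oxygen-stabilised tertiary benzylic cation; under these reversible conditions the alkene mixture should drain to the conjugated trisubstituted alkene with the two aryl groups trans (E), the thermodynamic isomer.

Step 8
Reactants: 10 (E)-1-[4-(benzyloxy)-3,5-dimethoxyphenyl]-2-[2-(benzyloxy)-4-(triisopropylsilyloxy)phenyl]prop-1-ene
Product: 11 (R)-1-[4-(benzyloxy)-3,5-dimethoxyphenyl]-2-[2-(benzyloxy)-4-(triisopropylsilyloxy)phenyl]propane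
Conditions: H2 (50 bar), [Ir(cod)(L)][B(3,5-(CF3)2C6H3)4] (1 mol %; L = (S)-4-tert-butyl-2-[2-(di-o-tolylphosphino)phenyl]-4,5-dihydrooxazole), CH2Cl2, 25 °C
Reagents that add atoms: none
Why: Iridium-catalysed asymmetric hydrogenation of an unfunctionalised trisubstituted alkene (Pfaltz type), for which (E)-1,2-diarylpropenes are the benchmark substrates. By analogy with (E)-α-methylstilbene the (S)-ligand is expected to give the R centre (the future C3); the antipodal complex is used if the ortho-benzyloxy group reverses the sense.

Step 9
Reactants: 11 (R)-1-[4-(benzyloxy)-3,5-dimethoxyphenyl]-2-[2-(benzyloxy)-4-(triisopropylsilyloxy)phenyl]propane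
Product: 12 (R)-4-{2-[2-hydroxy-4-(triisopropylsilyloxy)phenyl]propyl}-2,6-dimethoxyphenol
Conditions: H2 (1 atm), 10% Pd/C, EtOAc–EtOH 1:1, rt
Reagents that add atoms: none
Why: Hydrogenolysis of two aryl benzyl ethers; the aryl silyl ether and the stereocentre, which carries no heteroatom, are not affected.

Step 10
Reactants: 12 (R)-4-{2-[2-hydroxy-4-(triisopropylsilyloxy)phenyl]propyl}-2,6-dimethoxyphenol
Product: 14 2,6-dimethoxy-4-[(2S,3S)-3-methyl-6-(triisopropylsilyloxy)-2,3-dihydrobenzofuran-2-yl]phenol, via para-quinone methide 13 (not isolated)
Conditions: Ag2O (1.5 equiv), 4 Å MS, CH2Cl2 (0.02 M), rt, dark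
Reagents that add atoms: none
Why: Oxidative para-quinone methide formation followed by intramolecular oxa-Michael (1,6-conjugate) addition, the reaction type known from Ag2O oxidations of 4-alkyl-2,6-dimethoxyphenols and from biomimetic dihydrobenzofuran neolignan syntheses. Ag2O removes two electrons and two protons (O–H and benzylic C–H) from the dimethoxyphenol unit of 12 to give 13, whose exocyclic carbon is the future C2. The C7a phenol adds to that carbon in a 5-exo-trig closure (O1–C2 formed, ring B closed) and the quinoid ring rearomatises to the free phenol. The new stereocentre C2 is controlled by the existing C3: in 13 the C3–H bond lies in the plane of the quinoid ring to minimise allylic strain, so the phenol held on C3 attacks the face that places the aryl group anti to the C3 methyl, giving the 2,3-trans (2S,3S) ring. Trans is also the thermodynamic isomer, and because the product keeps the free para-hydroxyl the closure can reverse on the basic oxide surface, so any cis isomer should drain to trans. The selectivity the step needs is oxidation of the right ring: the 2,6-dimethoxy-4-alkylphenol is much easier to oxidise than the ring A phenol, which has only a meta-silyloxy group and deliberately no C5 oxygen. Over-oxidation of 14 is limited by the small excess of oxidant, dilution and exclusion of light.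

Step 11
Reactants: 14 2,6-dimethoxy-4-[(2S,3S)-3-methyl-6-(triisopropylsilyloxy)-2,3-dihydrobenzofuran-2-yl]phenol
Product: 15 triisopropyl{[(2S,3S)-3-methyl-2-(3,4,5-trimethoxyphenyl)-2,3-dihydrobenzofuran-6-yl]oxy}silane
Conditions: MeI (3 equiv), K2CO3 (2 equiv), acetone, 40 °C
Reagents that add atoms: iodomethane, CI
Why: Williamson methylation of the hindered phenol, the reaction used routinely on phenolic 2-aryl-2,3-dihydrobenzofurans; ring B is not expected to open under carbonate at 40 °C, and the silyl ether is retained.

Step 12
Reactants: 15 triisopropyl{[(2S,3S)-3-methyl-2-(3,4,5-trimethoxyphenyl)-2,3-dihydrobenzofuran-6-yl]oxy}silane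
Product: 16 (2S,3S)-3-methyl-2-(3,4,5-trimethoxyphenyl)-2,3-dihydrobenzofuran-6-ol
Conditions: Bu4NF (1.1 equiv), AcOH (1.1 equiv), THF, 0 °C
Reagents that add atoms: none
Why: Fluoride-induced cleavage of an aryl silyl ether, driven by Si–F bond formation; acetic acid buffering keeps the phenoxide concentration low.

Step 13
Reactants: 16 (2S,3S)-3-methyl-2-(3,4,5-trimethoxyphenyl)-2,3-dihydrobenzofuran-6-ol
Product: 17 (2S,3S)-3-methyl-2-(3,4,5-trimethoxyphenyl)-2,3-dihydrobenzofuran-5,6-dione
Conditions: IBX (1.2 equiv), DMF, rt, dark; cold aqueous work-up, used at once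
Reagents that add atoms: 2-iodoxybenzoic acid (IBX), O=C1OI(=O)(O)c2ccccc12
Why: IBX-mediated dearomatising ortho-oxygenation of a phenol to an ortho-quinone: the phenol binds to iodine, oxygen is transferred within the complex to an ortho carbon, and the catechol–iodine species collapses to the quinone. The para position (C3a) is blocked, and of the two ortho positions C5 (para to O1, unhindered) is expected to react in preference to C7 (between two oxygens); no stereocentre is touched.

Step 14
Reactants: 17 (2S,3S)-3-methyl-2-(3,4,5-trimethoxyphenyl)-2,3-dihydrobenzofuran-5,6-dione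
Product: 18 (2S,3S,5S)-5-allyl-5-hydroxy-3-methyl-2-(3,4,5-trimethoxyphenyl)-2,3-dihydrobenzofuran-6(5H)-one
Conditions: allyl-B(OiPr)2 (1.5 equiv), 3,3'-dibromo-1,1'-bi-2-naphthol (15 mol %; the enantiomer that delivers the 5S alcohol), PhCF3–toluene 3:1, −35 °C; pH 7 buffer at 0 °C
Reagents that add atoms: allyldiisopropoxyborane, C=CCB(OC(C)C)OC(C)C
Why: Proposed new method: the chiral biphenol exchanges one isopropoxy group on boron to give a more Lewis acidic, hydrogen-bonded allylboronate, which binds the C5 carbonyl (the C6 carbonyl is deactivated as the vinylogous ester of O1) and transfers allyl through a closed six-membered chair transition state, so addition is 1,2 and at C5 rather than conjugate. To reach 5S the allyl group must arrive on the Re face of C5=O, the face syn to the C3 methyl; C2 and C3 are too far away to help, so the catalyst must supply the control, with the C6-acyl flank taking the place of the larger substituent in the model for aryl ketones (the route is written for the diol enantiomer that gives Re attack). The closest known reaction type is the chiral-biphenol-catalysed asymmetric allylboration of aryl and alkenyl ketones, together with allylborations of cyclic 1,2-dicarbonyl compounds such as isatins; an ortho-quinone carbonyl has not been shown as the acceptor.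

Step 15
Reactants: 18 (2S,3S,5S)-5-allyl-5-hydroxy-3-methyl-2-(3,4,5-trimethoxyphenyl)-2,3-dihydrobenzofuran-6(5H)-one
Product: 19 (2S,3S,5S)-5-allyl-5-methoxy-3-methyl-2-(3,4,5-trimethoxyphenyl)-2,3-dihydrobenzofuran-6(5H)-one (the target)
Conditions: MeI (20 equiv), Ag2O (3 equiv), 4 Å MS, CH2Cl2, rt, dark
Reagents that add atoms: iodomethane, CI
Why: Purdie methylation (MeI/Ag2O) of the tertiary carbinol under near-neutral conditions, with retention at C5. A free alkoxide is avoided because it would trigger an anionic oxy-Cope shift of the allyl group to C3a; acids and methyl triflate are avoided because they would start dienone–phenol chemistry; and the reaction is kept at room temperature because the product can undergo [3,3] shifts on heating.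

## Compound list

1 | 2',4'-dihydroxyacetophenone | CC(=O)c1ccc(O)cc1O | starting material
2 | 1-[2-hydroxy-4-(triisopropylsilyloxy)phenyl]ethan-1-one | CC(=O)c1ccc(O[Si](C(C)C)(C(C)C)C(C)C)cc1O | intermediate
3 | 1-[2-(benzyloxy)-4-(triisopropylsilyloxy)phenyl]ethan-1-one | CC(=O)c1ccc(O[Si](C(C)C)(C(C)C)C(C)C)cc1OCc1ccccc1 | intermediate
4 | syringaldehyde | COc1cc(C=O)cc(OC)c1O | starting material
5 | 4-(benzyloxy)-3,5-dimethoxybenzaldehyde | COc1cc(C=O)cc(OC)c1OCc1ccccc1 | intermediate
6 | [4-(benzyloxy)-3,5-dimethoxyphenyl]methanol | COc1cc(CO)cc(OC)c1OCc1ccccc1 | intermediate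
7 | 2-(benzyloxy)-5-(chloromethyl)-1,3-dimethoxybenzene | COc1cc(CCl)cc(OC)c1OCc1ccccc1 | intermediate
8 | [4-(benzyloxy)-3,5-dimethoxybenzyl]magnesium chloride | COc1cc(C[Mg]Cl)cc(OC)c1OCc1ccccc1 | intermediate (formed in the flask, not isolated)
9 | 1-[4-(benzyloxy)-3,5-dimethoxyphenyl]-2-[2-(benzyloxy)-4-(triisopropylsilyloxy)phenyl]propan-2-ol (racemic) | CC(O)(Cc1cc(OC)c(OCc2ccccc2)c(OC)c1)c1ccc(O[Si](C(C)C)(C(C)C)C(C)C)cc1OCc1ccccc1 | intermediate
10 | (E)-1-[4-(benzyloxy)-3,5-dimethoxyphenyl]-2-[2-(benzyloxy)-4-(triisopropylsilyloxy)phenyl]prop-1-ene | C/C(=C\c1cc(OC)c(OCc2ccccc2)c(OC)c1)c1ccc(O[Si](C(C)C)(C(C)C)C(C)C)cc1OCc1ccccc1 | intermediate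
11 | (R)-1-[4-(benzyloxy)-3,5-dimethoxyphenyl]-2-[2-(benzyloxy)-4-(triisopropylsilyloxy)phenyl]propane | C[C@H](Cc1cc(OC)c(OCc2ccccc2)c(OC)c1)c1ccc(O[Si](C(C)C)(C(C)C)C(C)C)cc1OCc1ccccc1 | intermediate
12 | (R)-4-{2-[2-hydroxy-4-(triisopropylsilyloxy)phenyl]propyl}-2,6-dimethoxyphenol | C[C@H](Cc1cc(OC)c(O)c(OC)c1)c1ccc(O[Si](C(C)C)(C(C)C)C(C)C)cc1O | intermediate (key-step precursor)
13 | 4-{(R)-2-[2-hydroxy-4-(triisopropylsilyloxy)phenyl]propylidene}-2,6-dimethoxycyclohexa-2,5-dien-1-one | C[C@H](C=C1C=C(OC)C(=O)C(OC)=C1)c1ccc(O[Si](C(C)C)(C(C)C)C(C)C)cc1O | intermediate (formed in the flask, not isolated)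
14 | 2,6-dimethoxy-4-[(2S,3S)-3-methyl-6-(triisopropylsilyloxy)-2,3-dihydrobenzofuran-2-yl]phenol | C[C@@H]1[C@@H](c2cc(OC)c(O)c(OC)c2)Oc2cc(O[Si](C(C)C)(C(C)C)C(C)C)ccc12 | intermediate (key-step product)
15 | triisopropyl{[(2S,3S)-3-methyl-2-(3,4,5-trimethoxyphenyl)-2,3-dihydrobenzofuran-6-yl]oxy}silane | C[C@@H]1[C@@H](c2cc(OC)c(OC)c(OC)c2)Oc2cc(O[Si](C(C)C)(C(C)C)C(C)C)ccc12 | intermediate
16 | (2S,3S)-3-methyl-2-(3,4,5-trimethoxyphenyl)-2,3-dihydrobenzofuran-6-ol | C[C@@H]1[C@@H](c2cc(OC)c(OC)c(OC)c2)Oc2cc(O)ccc12 | intermediate
17 | (2S,3S)-3-methyl-2-(3,4,5-trimethoxyphenyl)-2,3-dihydrobenzofuran-5,6-dione | C[C@@H]1[C@@H](c2cc(OC)c(OC)c(OC)c2)OC2=CC(=O)C(=O)C=C12 | intermediate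
18 | (2S,3S,5S)-5-allyl-5-hydroxy-3-methyl-2-(3,4,5-trimethoxyphenyl)-2,3-dihydrobenzofuran-6(5H)-one | C=CC[C@]1(O)C=C2C(=CC1=O)O[C@H](c1cc(OC)c(OC)c(OC)c1)[C@H]2C | intermediate
19 | (2S,3S,5S)-5-allyl-5-methoxy-3-methyl-2-(3,4,5-trimethoxyphenyl)-2,3-dihydrobenzofuran-6(5H)-one | C=CC[C@]1(OC)C=C2C(=CC1=O)O[C@H](c1cc(OC)c(OC)c(OC)c1)[C@H]2C | target

## Step count and least certain steps

Total step count: 15. Longest linear sequence: 13 steps (from 4 through steps 3–15); the ring A branch (steps 1–2) joins at step 6.

**Step 14** (the step that bears the label "Proposed new method:").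
- What may go wrong: poor facial selectivity. The quinone carbonyl is very electrophilic, so uncatalysed background addition of the boronate can compete. The two flanks of C5 (C4–H and the C6 carbonyl) are both flat and may be poorly distinguished. Any small substrate bias should favour the face away from the C3 methyl, which is the wrong one. Redox reaction between the quinone and the naphthol catalyst is a second concern.
- Fallback, known chemistry, setting out from 17 and returning at 18: indium-mediated Barbier allylation (allyl bromide, In powder, THF–H2O, 0 °C) is an established 1,2-addition to ortho-quinones and 1,2-diones. It should give the C5 adducts without facial control, that is 18 together with its epimer (2S,3S,5R)-5-allyl-5-hydroxy-3-methyl-2-(3,4,5-trimethoxyphenyl)-2,3-dihydrobenzofuran-6(5H)-one F1. The two are diastereomers and would be separated by chromatography on silica or preparative HPLC below room temperature. This replaces reagent control by separation, at the cost of about half the material, and 18 goes on to step 15.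

**Step 10** (key step).
- What may go wrong: over-oxidation. The product keeps a free para-hydroxyl and a benzylic C2–H, so a second oxidation and tautomerisation to the aromatic benzofuran is possible. Tautomerisation of 13 to the styrene, or radical coupling of phenoxyl radicals, could compete if the closure is slow.
- Fallback, setting out from 10 and returning at 14, with the C2 oxidation level put in by hydroboration instead of by an oxidant:
  - Asymmetric hydroboration of 10 with monoisopinocampheylborane (antipode chosen to set the methine as in 12; THF, −25 °C) and NaOH/H2O2 places boron on the less substituted benzylic carbon. Syn addition should give (1S,2S)-1-[4-(benzyloxy)-3,5-dimethoxyphenyl]-2-[2-(benzyloxy)-4-(triisopropylsilyloxy)phenyl]propan-1-ol F2.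
  - Neutral hydrogenolysis (H2, Pd/C, EtOAc) should give 4-{(1S,2S)-1-hydroxy-2-[2-hydroxy-4-(triisopropylsilyloxy)phenyl]propyl}-2,6-dimethoxyphenol F3.
  - Catalytic pyridinium p-toluenesulfonate in CH2Cl2 at 0 °C should ionise the para-hydroxybenzylic alcohol to the same quinone methide 13 without any oxidant, and trans closure gives 14.
  - The enantiomeric purity from this hydroboration is expected to be lower than from step 8 and would have to be raised by crystallisation.

**Step 13.**
- What may go wrong: oxygenation at C7 instead of C5, or loss of the quinone by dimerisation or by tautomerisation through the C3–H bond, which would also erode the C3 configuration.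
- Fallback, setting out from 16 and returning at 17, with the C5 oxygen introduced by formylation and Dakin oxidation:
  - Magnesium-mediated ortho-formylation (MgCl2, Et3N, paraformaldehyde, MeCN, 70 °C) is known to take the ortho position para to a meta-alkoxy group. It should give (2S,3S)-6-hydroxy-3-methyl-2-(3,4,5-trimethoxyphenyl)-2,3-dihydrobenzofuran-5-carbaldehyde F4.
  - Dakin oxidation (H2O2, NaOH, 0 °C, under argon) should give (2S,3S)-3-methyl-2-(3,4,5-trimethoxyphenyl)-2,3-dihydrobenzofuran-5,6-diol F5.
  - Oxidation of the catechol with Ag2O in CH2Cl2 at 0 °C should give 17.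

**Step 7.**
- What may go wrong: incomplete geometric control. The Z alkene and the 1,1-disubstituted isomer may persist, and the acid may cause cationic dimerisation of the electron-rich alkene. Any Z isomer carried into step 8 lowers the enantiomeric purity of 11 directly.
- Fallback, setting out from 3 and returning at 11, which avoids the trisubstituted alkene and sets the stereocentre by hydroboration:
  - Wittig methylenation of 3 (Ph3PCH3Br, KOtBu, THF) should give 2-(benzyloxy)-1-(prop-1-en-2-yl)-4-(triisopropylsilyloxy)benzene F6.
  - Cobalt-catalysed asymmetric hydroboration of this 1,1-disubstituted aryl alkene (HBpin, a chiral oxazoline iminopyridine CoCl2 complex activated with NaBHEt3, ligand antipode chosen for the R centre) should give (R)-2-{2-[2-(benzyloxy)-4-(triisopropylsilyloxy)phenyl]propyl}-4,4,5,5-tetramethyl-1,3,2-dioxaborolane F7.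
  - B-alkyl Suzuki–Miyaura coupling (Pd(OAc)2, RuPhos, K3PO4, toluene–H2O, 80 °C) with 2-(benzyloxy)-5-bromo-1,3-dimethoxybenzene F8 should give 11. F8 is made from commercial 4-bromo-2,6-dimethoxyphenol with BnBr and K2CO3.

## Further compounds

F1 | step 14 | (2S,3S,5R)-5-allyl-5-hydroxy-3-methyl-2-(3,4,5-trimethoxyphenyl)-2,3-dihydrobenzofuran-6(5H)-one | C=CC[C@@]1(O)C=C2C(=CC1=O)O[C@H](c1cc(OC)c(OC)c(OC)c1)[C@H]2C
F2 | step 10 | (1S,2S)-1-[4-(benzyloxy)-3,5-dimethoxyphenyl]-2-[2-(benzyloxy)-4-(triisopropylsilyloxy)phenyl]propan-1-ol | C[C@H]([C@H](O)c1cc(OC)c(OCc2ccccc2)c(OC)c1)c1ccc(O[Si](C(C)C)(C(C)C)C(C)C)cc1OCc1ccccc1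
F3 | step 10 | 4-{(1S,2S)-1-hydroxy-2-[2-hydroxy-4-(triisopropylsilyloxy)phenyl]propyl}-2,6-dimethoxyphenol | C[C@H]([C@H](O)c1cc(OC)c(O)c(OC)c1)c1ccc(O[Si](C(C)C)(C(C)C)C(C)C)cc1O
F4 | step 13 | (2S,3S)-6-hydroxy-3-methyl-2-(3,4,5-trimethoxyphenyl)-2,3-dihydrobenzofuran-5-carbaldehyde | C[C@@H]1[C@@H](c2cc(OC)c(OC)c(OC)c2)Oc2cc(O)c(C=O)cc12
F5 | step 13 | (2S,3S)-3-methyl-2-(3,4,5-trimethoxyphenyl)-2,3-dihydrobenzofuran-5,6-diol | C[C@@H]1[C@@H](c2cc(OC)c(OC)c(OC)c2)Oc2cc(O)c(O)cc12
F6 | step 7 | 2-(benzyloxy)-1-(prop-1-en-2-yl)-4-(triisopropylsilyloxy)benzene | C=C(C)c1ccc(O[Si](C(C)C)(C(C)C)C(C)C)cc1OCc1ccccc1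
F7 | step 7 | (R)-2-{2-[2-(benzyloxy)-4-(triisopropylsilyloxy)phenyl]propyl}-4,4,5,5-tetramethyl-1,3,2-dioxaborolane | C[C@H](CB1OC(C)(C)C(C)(C)O1)c1ccc(O[Si](C(C)C)(C(C)C)C(C)C)cc1OCc1ccccc1
F8 | step 7 | 2-(benzyloxy)-5-bromo-1,3-dimethoxybenzene | COc1cc(Br)cc(OC)c1OCc1ccccc1
A1 | alternative 1 | (2S,3S,5S)-5-allyl-5-methoxy-3-methyl-4-(triethylsilyloxy)-2-(3,4,5-trimethoxyphenyl)-3,3a,4,5-tetrahydrobenzofuran-6(2H)-one (C3a and C4 unspecified) | C=CC[C@]1(OC)C(O[Si](CC)(CC)CC)C2C(=CC1=O)O[C@H](c1cc(OC)c(OC)c(OC)c1)[C@H]2C
A2 | alternative 1 | (4S,5S)-3-[(2S)-2-acetyl-2-methoxy-1-(triethylsilyloxy)pent-4-en-1-yl]-4-methyl-5-(3,4,5-trimethoxyphenyl)oxolan-2-one (C3 and the silyloxy carbon unspecified) | C=CC[C@@](OC)(C(C)=O)C(O[Si](CC)(CC)CC)C1C(=O)O[C@H](c2cc(OC)c(OC)c(OC)c2)[C@H]1C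
A3 | alternative 2 | (3S)-6-methoxy-3-methyl-2,3-dihydrobenzofuran-2,5-diol (lactol epimers) | C[C@@H]1C(O)Oc2cc(OC)c(O)cc12
A4 | alternative 2 | 2-methoxy-1,4-benzoquinone | COC1=CC(=O)C=CC1=O
A5 | alternative 2 | propanal | CCC=O
A6 | alternative 3 | (2S,3S)-3-methyl-2-(3,4,5-trimethoxyphenyl)-2,3-dihydrobenzofuran-5,6-dione (identical with 17) | C[C@@H]1[C@@H](c2cc(OC)c(OC)c(OC)c2)OC2=CC(=O)C(=O)C=C12
A7 | alternative 3 | 4-[(1S,2S)-1-hydroxy-1-(3,4,5-trimethoxyphenyl)propan-2-yl]benzene-1,2-diol | C[C@H]([C@H](O)c1cc(OC)c(OC)c(OC)c1)c1ccc(O)c(O)c1
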